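**Retrosynthetic overview**
The strategy rests on ring C (O1, C2, C3, C4, C4a, C8a). Without the C4 oxygen it is a 3-methoxybenzopyrylium cation that already carries the C3 methoxy group, ring A and ring B.
Last disconnection: the para-related 2'-OH and 5'-OH of ring B come from a 2',4',5'-trimethoxyphenyl ring, by oxidative demethylation to the 2',5'-quinone and then reduction. The 4'-OMe has no para partner and stays.
Second disconnection: the C4 carbonyl comes from the C4 methylene of the 4H-flavene, which is the hydride adduct of the flavylium cation.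
Key disconnection: C3–C4 and O1–C2 are cut together. This gives 2-hydroxy-4,6-dimethoxybenzaldehyde (ring A and C4) and 2-methoxy-1-(2,4,5-trimethoxyphenyl)ethanone (ring B, C2, C3 and the 3-OMe). The ketone comes from an aryl bromide and a Weinreb amide.
Ring order: rings A and B are bought, and ring C is the only ring formed (step 2). The target has no stereocentre.

Key step: step 2

Assumption: 1-bromo-2,4,5-trimethoxybenzene (1) and N,2-dimethoxy-N-methylacetamide (2) are bought as catalogue chemicals. Flavonoid numbering (O1, C2 to C8a, primed positions in ring B) is used throughout.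

**Route**

Step 1
Reactants: 1 1-bromo-2,4,5-trimethoxybenzene; 2 N,2-dimethoxy-N-methylacetamide
Product: 5 2-methoxy-1-(2,4,5-trimethoxyphenyl)ethanone, via aryllithium 3 (not isolated), via tetrahedral lithium adduct 4 (not isolated)
Conditions: n-BuLi (1.05 equiv), THF, −78 °C, 30 min; then 2, −78 to 0 °C; 1 M aq HCl quench
Reagents that add atoms: N,2-dimethoxy-N-methylacetamide (2), COCC(=O)N(C)OC
Why: Bromine–lithium exchange followed by a Weinreb ketone synthesis places the acyl group on the carbon that carried bromine and stops at the ketone because chelated adduct 4 holds until the quench, and it avoids a Lewis-acid Friedel–Crafts acylation, in which the methoxyacetyl cation tends to lose CO and the ortho methyl ether tends to be cleaved.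

Step 2
Reactants: 5 2-methoxy-1-(2,4,5-trimethoxyphenyl)ethanone; 6 2-hydroxy-4,6-dimethoxybenzaldehyde
Product: 9 3,5,7-trimethoxy-2-(2,4,5-trimethoxyphenyl)chromenylium chloride, via chalcone 7 (not isolated), via hemiketal 8 (not isolated)
Conditions: HCl (g, to saturation), EtOAc, 0 °C; then 0–5 °C, 24–48 h; Et2O, filtration
Reagents that add atoms: hydrogen chloride, Cl
Why: HCl enolises ketone 5 at its only α-methylene and the enol adds to the protonated formyl group of 6, which forms C3–C4; loss of water gives chalcone 7, whose alkene geometry is mobile in acid because ring A pushes electron density into the protonated enone. In the geometry that holds ring A and the aroyl group cis, the ring A hydroxyl adds to the protonated ketone carbon, which forms O1–C2 and closes ring C in the 6-exo-trig mode to hemiketal 8, and ionisation of the C2 hydroxyl then gives the aromatic pyrylium ring of 9. The closest known reaction type is the classical acid-catalysed condensation of o-hydroxybenzaldehydes with ω-methoxyacetophenones to 3-methoxyflavylium salts, an aldol condensation followed by cyclodehydration. No stereocentre is created in 9, since the only sp3 centre on the way, C2 of 8, is flattened on ionisation. The step needs cross-condensation in one orientation: 6 has no α-hydrogen, 5 has one enolisable carbon and 6 has one free hydroxyl, ortho to the formyl group, so C3–C4 and O1–C2 are the only bonds that can form. The chloride should crystallise from EtOAc–Et2O, which pulls the reversible steps forward and takes the cation, electrophilic at C4, out of reach of the electron-rich ring A of unreacted 6.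

Step 3
Reactants: 9 3,5,7-trimethoxy-2-(2,4,5-trimethoxyphenyl)chromenylium chloride
Product: 10 3,5,7-trimethoxy-2-(2,4,5-trimethoxyphenyl)-4H-chromene
Conditions: LiAlH4 (0.5 equiv), THF, 0 °C, argon; aq NaOH work-up; used without delay
Reagents that add atoms: none
Why: Hydride addition to a benzopyrylium cation, a reduction known to turn 3-methoxyflavylium salts into flav-2-enes, should take place at C4 because C2 is screened by the twisted, ortho-methoxylated ring B and by the 3-OMe group and because the C4 adduct keeps the C2=C3 enol ether conjugated with ring B, while the basic work-up spares that acid-labile enol ether.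

Step 4
Reactants: 10 3,5,7-trimethoxy-2-(2,4,5-trimethoxyphenyl)-4H-chromene
Product: 12 3,5,7-trimethoxy-2-(2,4,5-trimethoxyphenyl)-4H-chromen-4-one, via C4 tert-butyl peroxide 11 (not isolated)
Conditions: Rh2(cap)4 (dirhodium tetrakis(caprolactamate), 1 mol %), t-BuOOH (5.5 M in decane, 5 equiv), K2CO3 (0.5 equiv), CH2Cl2, rt
Reagents that add atoms: tert-butyl hydroperoxide, CC(C)(C)OO
Why: Metal-catalysed allylic and benzylic C–H oxidation with t-BuOOH (the xanthene-to-xanthone type of oxidation) should pick the C4–H bonds, the weakest in 10 because they are benzylic to ring A and allylic to the C2=C3 enol ether; the tert-butylperoxyl radical abstracts hydrogen, the delocalised radical is captured at its less hindered end C4 to give 11, and K2CO3 triggers Kornblum–DeLaMare loss of tert-butanol to the vinylogous ester 12, which should resist further oxidation.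

Step 5
Reactants: 12 3,5,7-trimethoxy-2-(2,4,5-trimethoxyphenyl)-4H-chromen-4-one
Product: 13 2-methoxy-5-(3,5,7-trimethoxy-4-oxo-4H-chromen-2-yl)cyclohexa-2,5-diene-1,4-dione
Conditions: (NH4)2Ce(NO3)6 (2.5 equiv), MeCN–H2O (2:1), 0 °C, 15–30 min
Reagents that add atoms: water, O
Why: In this oxidative demethylation of a para-dimethoxyarene, electron transfer should start at ring B, the most electron-rich ring because rings A and C are deactivated by the C4 carbonyl; water then adds at C2' and C5', the only para-related pair of methoxy-bearing carbons, methanol leaves twice, and the 4'-OMe stays as the vinylogous ester of the p-quinone.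

Step 6
Reactants: 13 2-methoxy-5-(3,5,7-trimethoxy-4-oxo-4H-chromen-2-yl)cyclohexa-2,5-diene-1,4-dione
Product: 14 5-O-methyloxyayanin-A, 2-(2,5-dihydroxy-4-methoxyphenyl)-3,5,7-trimethoxy-4H-chromen-4-one
Conditions: Na2S2O4 (3 equiv), EtOAc–H2O, rt, argon
Reagents that add atoms: none
Why: Dithionite reduction of a p-benzoquinone to the hydroquinone is fast in a two-phase system and should leave the chromone carbonyl, the C2=C3 bond and the four methyl ethers alone, so that only the 2'-OH and 5'-OH groups are unveiled.

**Compound list**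
1 | 1-bromo-2,4,5-trimethoxybenzene | COc1cc(OC)c(OC)cc1Br | starting material
2 | N,2-dimethoxy-N-methylacetamide | COCC(=O)N(C)OC | starting material
3 | (2,4,5-trimethoxyphenyl)lithium | [Li]c1cc(OC)c(OC)cc1OC | intermediate
4 | lithium 2-methoxy-1-[methoxy(methyl)amino]-1-(2,4,5-trimethoxyphenyl)ethan-1-olate (racemic) | COCC([O-])(N(C)OC)c1cc(OC)c(OC)cc1OC.[Li+] | intermediate
5 | 2-methoxy-1-(2,4,5-trimethoxyphenyl)ethanone | COCC(=O)c1cc(OC)c(OC)cc1OC | intermediate
6 | 2-hydroxy-4,6-dimethoxybenzaldehyde | COc1cc(O)c(C=O)c(OC)c1 | starting material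
7 | (E)-3-(2-hydroxy-4,6-dimethoxyphenyl)-2-methoxy-1-(2,4,5-trimethoxyphenyl)prop-2-en-1-one (ring A and aroyl group cis) | COc1cc(O)c(/C=C(/OC)C(=O)c2cc(OC)c(OC)cc2OC)c(OC)c1 | intermediate
8 | 3,5,7-trimethoxy-2-(2,4,5-trimethoxyphenyl)-2H-chromen-2-ol (racemic) | COc1cc(OC)c2C=C(OC)C(O)(c3cc(OC)c(OC)cc3OC)Oc2c1 | intermediate
9 | 3,5,7-trimethoxy-2-(2,4,5-trimethoxyphenyl)chromenylium chloride | COc1cc(OC)c2cc(OC)c(-c3cc(OC)c(OC)cc3OC)[o+]c2c1.[Cl-] | intermediate
10 | 3,5,7-trimethoxy-2-(2,4,5-trimethoxyphenyl)-4H-chromene | COc1cc(OC)c2CC(OC)=C(c3cc(OC)c(OC)cc3OC)Oc2c1 | intermediate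
11 | 4-(tert-butylperoxy)-3,5,7-trimethoxy-2-(2,4,5-trimethoxyphenyl)-4H-chromene (racemic) | COc1cc(OC)c2C(OOC(C)(C)C)C(OC)=C(c3cc(OC)c(OC)cc3OC)Oc2c1 | intermediate
12 | 3,5,7-trimethoxy-2-(2,4,5-trimethoxyphenyl)-4H-chromen-4-one | COc1cc(OC)c2c(=O)c(OC)c(-c3cc(OC)c(OC)cc3OC)oc2c1 | intermediate
13 | 2-methoxy-5-(3,5,7-trimethoxy-4-oxo-4H-chromen-2-yl)cyclohexa-2,5-diene-1,4-dione | COc1cc(OC)c2c(=O)c(OC)c(C3=CC(=O)C(OC)=CC3=O)oc2c1 | intermediate
14 | 5-O-methyloxyayanin-A, 2-(2,5-dihydroxy-4-methoxyphenyl)-3,5,7-trimethoxy-4H-chromen-4-one | COc1cc(OC)c2c(=O)c(OC)c(-c3cc(O)c(OC)cc3O)oc2c1 | target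

Total step count: 6
Longest linear sequence: 6 steps (1 → 5 → 9 → 10 → 12 → 13 → 14)

**Steps most likely to fail**

1. Step 4.
- **Risk:** The delocalised radical may lose an electron and fall back to the flavylium cation. Oxygen may be captured at C2 in place of C4. The very electron-rich C2=C3 bond, which carries oxygen on both carbons, may be epoxidised or cleaved.
- **Fallback (sets out from 9, returns at 12):** The polarity is reversed, so that C4 becomes the nucleophilic carbon.
  - NaOMe in MeOH at 0 °C adds the hard oxygen nucleophile at C2 of 9. This should give 2,3,5,7-tetramethoxy-2-(2,4,5-trimethoxyphenyl)-2H-chromene F1.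
  - In F1 the C3=C4 bond is an enol ether whose nucleophilic end is C4. A Rubottom-type oxidation with mCPBA (NaHCO3 buffer, MeOH–CH2Cl2, −20 °C) must therefore put the new oxygen on C4, while methanol is taken up at C3. The product is 2,3,3,5,7-pentamethoxy-2-(2,4,5-trimethoxyphenyl)chroman-4-ol F2, as a mixture of diastereomers.
  - F2 already stands at the oxidation level of the flavone. Catalytic p-TsOH in warm toluene removes two molecules of methanol (the C3 methoxy group with the C4 hydrogen, then the C2 methoxy group) and ends at 12.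

2. Step 5.
- **Risk:** Electron transfer may also involve ring A, and ring B radical cations may couple at their free positions. Nitration may compete, the 4'-methyl may be lost along an ortho-quinone pathway, or the methoxyquinone may hydrolyse in the acidic medium.
- **Fallback (sets out from 2 and 6, returns at 14):** The two ring B oxygens that must end up free are carried as benzyl ethers, so that ring B never has to be oxidised.
  - Commercial 2-methoxyhydroquinone is benzylated (BnBr, K2CO3, DMF) to 1,4-bis(benzyloxy)-2-methoxybenzene F3.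
  - NBS in MeCN brominates para to the methoxy group and gives 1,4-bis(benzyloxy)-2-bromo-5-methoxybenzene F4.
  - Bromine–lithium exchange and acylation with 2, as in step 1, give 1-[2,5-bis(benzyloxy)-4-methoxyphenyl]-2-methoxyethanone F5.
  - Condensation of F5 with 6 in HCl–EtOAc, as in step 2, gives 2-[2,5-bis(benzyloxy)-4-methoxyphenyl]-3,5,7-trimethoxychromenylium chloride F6.
  - LiAlH4, as in step 3, gives 2-[2,5-bis(benzyloxy)-4-methoxyphenyl]-3,5,7-trimethoxy-4H-chromene F7.
  - The t-BuOOH oxidation of step 4 gives 2-[2,5-bis(benzyloxy)-4-methoxyphenyl]-3,5,7-trimethoxy-4H-chromen-4-one F8.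
  - Hydrogenolysis (H2, Pd/C, EtOAc–MeOH) then frees both phenols and ends at 14.

3. Step 3.
- **Risk:** Hydride may be delivered to C2 as well as to C4. The enol ether may hydrolyse or autoxidise during work-up.
- **Fallback (sets out from 9, returns at 10):** The hydrogens are placed on C3 and C4 by hydrogenation of the open-chain form, so that no hydride has to choose between C2 and C4.
  - Aqueous NaHCO3–EtOAc converts 9, by way of 8 and 7, into the more stable open form, (Z)-3-(2-hydroxy-4,6-dimethoxyphenyl)-2-methoxy-1-(2,4,5-trimethoxyphenyl)prop-2-en-1-one F9.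
  - H2 over Pd/C in EtOAc saturates the enone double bond to give racemic 3-(2-hydroxy-4,6-dimethoxyphenyl)-2-methoxy-1-(2,4,5-trimethoxyphenyl)propan-1-one F10.
  - Cyclodehydration of this o-hydroxydihydrochalcone with pyridinium p-toluenesulfonate in toluene over 4 Å molecular sieves closes O1–C2 again and loses water towards C3, which gives 10.

Further compounds
F1 | step 4 | 2,3,5,7-tetramethoxy-2-(2,4,5-trimethoxyphenyl)-2H-chromene (racemic) | COc1cc(OC)c2C=C(OC)C(OC)(c3cc(OC)c(OC)cc3OC)Oc2c1
F2 | step 4 | 2,3,3,5,7-pentamethoxy-2-(2,4,5-trimethoxyphenyl)chroman-4-ol (racemic, mixture of diastereomers) | COc1cc(OC)c2C(O)C(OC)(OC)C(OC)(c3cc(OC)c(OC)cc3OC)Oc2c1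
F3 | step 5 | 1,4-bis(benzyloxy)-2-methoxybenzene | COc1cc(OCc2ccccc2)ccc1OCc3ccccc3
F4 | step 5 | 1,4-bis(benzyloxy)-2-bromo-5-methoxybenzene | COc1cc(OCc2ccccc2)c(Br)cc1OCc3ccccc3
F5 | step 5 | 1-[2,5-bis(benzyloxy)-4-methoxyphenyl]-2-methoxyethanone | COCC(=O)c1cc(OCc2ccccc2)c(OC)cc1OCc3ccccc3
F6 | step 5 | 2-[2,5-bis(benzyloxy)-4-methoxyphenyl]-3,5,7-trimethoxychromenylium chloride | COc1cc(OC)c2cc(OC)c(-c3cc(OCc4ccccc4)c(OC)cc3OCc5ccccc5)[o+]c2c1.[Cl-]
F7 | step 5 | 2-[2,5-bis(benzyloxy)-4-methoxyphenyl]-3,5,7-trimethoxy-4H-chromene | COc1cc(OC)c2CC(OC)=C(c3cc(OCc4ccccc4)c(OC)cc3OCc5ccccc5)Oc2c1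
F8 | step 5 | 2-[2,5-bis(benzyloxy)-4-methoxyphenyl]-3,5,7-trimethoxy-4H-chromen-4-one | COc1cc(OC)c2c(=O)c(OC)c(-c3cc(OCc4ccccc4)c(OC)cc3OCc5ccccc5)oc2c1
F9 | step 3 | (Z)-3-(2-hydroxy-4,6-dimethoxyphenyl)-2-methoxy-1-(2,4,5-trimethoxyphenyl)prop-2-en-1-one | COc1cc(O)c(/C=C(\OC)C(=O)c2cc(OC)c(OC)cc2OC)c(OC)c1
F10 | step 3 | 3-(2-hydroxy-4,6-dimethoxyphenyl)-2-methoxy-1-(2,4,5-trimethoxyphenyl)propan-1-one (racemic) | COc1cc(O)c(CC(OC)C(=O)c2cc(OC)c(OC)cc2OC)c(OC)c1
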